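The ten-membered carbocycle is disconnected at C8–C9 as an anionic oxy-Cope product. The route exploits its Z C4=C5 alkene flanked by oxygenated C3 and C6 and its E C1–C10 unit (the later ring oxirane) standing 1,5 to the C6–C7 bond: C1–C6 with C10, C14 and C15 are a 4-silyloxy-isopiperitenone from (R)-carvone. The precursor is the trans-1,2-dialkenyl cyclohexenol formed from that enone and a metalated 2-methoxy-2,3-dihydrofuran. One [3,3] shift expands the six-membered ring to the germacrane ring, which then already carries the cis-fused O8–C12 acetal ring, both alkene geometries and the C7 and C8 centres. Lactone adjustment, methylenation, two acylations and a last epoxidation complete the synthesis.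

Key step: step 9

Remark on the chemistry: the acetal carbon C12 is carried as both epimers (the dihydrofuran reagent is racemic) until it becomes a lactone carbonyl; germacrane numbering is used for all ten-membered-ring compounds.

Step 1
Reactants: 1 (R)-(−)-carvone
Product: 2 (1R,5R)-cis-carveol
Conditions: NaBH4, CeCl3·7H2O, MeOH, −78 → 0 °C
Reagents that add atoms: none
Why: Luche reduction gives clean 1,2-reduction of the enone, and axial hydride delivery should place the new hydroxyl equatorial and cis to the isopropenyl group.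

Step 2
Reactants: 2 (1R,5R)-cis-carveol
Product: 3 (1S,5R)-trans-carveyl 4-nitrobenzoate
Conditions: 4-O2NC6H4CO2H, PPh3, DIAD, THF, 0 °C → rt
Reagents that add atoms: 4-nitrobenzoic acid, OC(=O)c1ccc(cc1)[N+](=O)[O-]
Why: Mitsunobu reaction, in which SN2 displacement of the oxyphosphonium group by the carboxylate inverts the carbinol carbon to (S), the configuration of C3 in the target.

Step 3
Reactants: 3 (1S,5R)-trans-carveyl 4-nitrobenzoate
Product: 4 (1S,5R)-trans-carveol
Conditions: K2CO3, MeOH, rt
Reagents that add atoms: none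
Why: Base-catalysed transesterification with methanol frees the alcohol without touching either stereocentre.

Step 4
Reactants: 4 (1S,5R)-trans-carveol
Product: 5 (1S,5R)-trans-carveol tert-butyldimethylsilyl ether
Conditions: TBSCl, imidazole, DMF, rt
Reagents that add atoms: tert-butyldimethylsilyl chloride, CC(C)(C)[Si](C)(C)Cl
Why: Standard silylation; the TBS ether should survive organolithium, KH, amide base and mild acid and is removed selectively near the end.

Step 5
Reactants: 5 (1S,5R)-trans-carveol tert-butyldimethylsilyl ether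
Product: 6 (4S,6R)-4-(tert-butyldimethylsilyloxy)-3-methyl-6-(prop-1-en-2-yl)cyclohex-2-en-1-one (silyloxy and isopropenyl trans)
Conditions: CrO3, 3,5-dimethylpyrazole, CH2Cl2, −20 °C
Reagents that add atoms: chromium trioxide, O=[Cr](=O)=O
Why: Allylic oxidation by the CrO3–3,5-dimethylpyrazole complex converts the ring methylene next to the trisubstituted alkene into the enone carbonyl (the future C6), the pattern known for limonene-type cyclohexenes that keep their isopropenyl group; both stereocentres stay untouched.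

Step 6
Reactants: 7 2,5-dimethoxytetrahydrofuran (isomer mixture)
Product: 8 2-methoxy-2,3-dihydrofuran (racemic)
Conditions: Me3SiOTf, i-Pr2NEt, CH2Cl2, −20 °C → rt
Reagents that add atoms: none
Why: Acetal-to-enol-ether elimination: the silyl triflate ionises one methoxy group and the hindered amine removes the neighbouring proton, while the product acetal, whose ring oxygen is now part of the enol ether, should ionise more slowly, which limits a second elimination to furan.

Step 7
Reactants: 8 2-methoxy-2,3-dihydrofuran (racemic)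
Product: 10 4-bromo-2-methoxy-2,3-dihydrofuran (racemic), via dibromide 9 (not isolated)
Conditions: Br2, CH2Cl2, −78 °C; then Et3N, −78 °C → rt
Reagents that add atoms: bromine, BrBr
Why: Electrophilic bromine addition to the enol ether followed by amine-induced dehydrobromination (the anomeric bromide ionises, the proton on the bromine-bearing carbon is lost) is the standard way from cyclic enol ethers to their β-bromo derivatives and leaves the base-stable methyl acetal alone.

Step 8
Reactants: 10 4-bromo-2-methoxy-2,3-dihydrofuran (racemic); 6 (4S,6R)-4-(tert-butyldimethylsilyloxy)-3-methyl-6-(prop-1-en-2-yl)cyclohex-2-en-1-one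
Product: 13 (1R,4S,6R)-4-(tert-butyldimethylsilyloxy)-1-(2-methoxy-2,3-dihydrofuran-4-yl)-3-methyl-6-(prop-1-en-2-yl)cyclohex-2-en-1-ol (alkenyl groups trans; both acetal epimers), via alkenyllithium 11 (not isolated), via alkenylcerium dichloride 12 (not isolated)
Conditions: t-BuLi (2 equiv), Et2O, −100 °C; CeCl3, THF, −78 °C; then 6, −78 °C; aq NH4Cl
Reagents that add atoms: none
Why: Bromine–lithium exchange at −100 °C should outrun ring opening of the β-oxido alkenyllithium, transmetalation to the weakly basic organocerium suppresses enolisation at the isopropenyl-bearing α-carbon, and the 1,2-addition to the carbonyl should occur on the face anti to the adjacent isopropenyl group, which sets the carbinol centre (R) with the two alkenyl groups trans.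

Step 9
Reactants: 13 trans-1,2-dialkenyl cyclohexenol
Product: 16 3β-(tert-butyldimethylsilyloxy)-8β,12-epoxy-12-methoxy-7αH-germacra-1(10)E,4Z-dien-6-one (3S,7R,8R; C12 epimers), via potassium alkoxide 14 (not isolated), via potassium enolate 15 (not isolated)
Conditions: KH, 18-crown-6, THF, 0 °C → rt; then AcOH, THF, −78 °C
Reagents that add atoms: none
Why: Deprotonation gives potassium alkoxide 14, whose charge-accelerated [3,3] shift (anionic oxy-Cope) cleaves the doubly allylic C1–C6 σ-bond and joins C8 to C9 through a chair transition state; the nearest precedent is the ring expansion of alkenyllithium adducts of isopiperitenone-type enones to (2Z,6E)-cyclodecadienones. The ten-membered ring arises by a four-atom enlargement of the cyclohexene (no end-to-end macrocyclisation), and the five-membered acetal ring comes through intact and ends cis-fused across C7–C8. C8 is fixed by transfer of chirality from the isopropenyl-bearing carbon, which itself becomes sp2: with both ring bonds pseudo-equatorial the ring-locked enol ether holds O8 anti to C6 and hence pseudo-equatorial, that is 8β, and the same chair gives the E C1=C10 alkene while Z C4=C5 is simply retained. C7 is fixed in the quench, since the fully substituted enolate 15 cannot swing through the ring and should take its proton at −78 °C on the outer face, cis to H8. The step needs the chair through the dihydrofuranyl alkene instead of a boat or the [3,3] path through the ring alkene, which the trans-diequatorial alkenyl groups of 13 secure, and it needs enolate 15 to retain O8, which is expected because the C8–O bond sits near the nodal plane of the exocyclic enolate, so that its expulsion would be the reverse of a 5-endo-trig closure.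

Step 10
Reactants: 16 ring-expanded keto methyl acetal
Product: 17 3β-(tert-butyldimethylsilyloxy)-12-hydroxy-8β,12-epoxy-7αH-germacra-1(10)E,4Z-dien-6-one (lactol, C12 epimers)
Conditions: pyridinium p-toluenesulfonate (cat.), acetone–H2O, rt
Reagents that add atoms: water, O
Why: Mild acid-catalysed acetal hydrolysis of the 2-methoxytetrahydrofuran unit, under which the secondary TBS ether and the β-alkoxy ketone should persist.

Step 11
Reactants: 17 keto lactol
Product: 18 3β-(tert-butyldimethylsilyloxy)-6-oxo-7αH-germacra-1(10)E,4Z-dien-8β,12-olide (cis-fused lactone)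
Conditions: PhI(OAc)2, TEMPO (cat.), CH2Cl2, rt
Reagents that add atoms: none
Why: Oxoammonium (TEMPO) oxidation of the lactol to the γ-lactone runs without base, so the β-acyloxy ketone should neither eliminate nor epimerise at C7, and the two C12 epimers converge.

Step 12
Reactants: 18 6-oxo-8β,12-lactone
Product: 19 3β-(tert-butyldimethylsilyloxy)-6α-hydroxy-7αH-germacra-1(10)E,4Z-dien-8β,12-olide
Conditions: NaBH4, CeCl3·7H2O, MeOH, −78 °C
Reagents that add atoms: none
Why: Luche 1,2-reduction of the enone carbonyl, with hydride delivered to the outer face of the ring (the face turned away from the transannular C1=C10 unit in the conformer left by the ring expansion), should give the 6α-alcohol with O6 trans to C11 across C6–C7.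

Step 13
Reactants: 19 6α-hydroxy-8β,12-lactone
Product: 20 3β-(tert-butyldimethylsilyloxy)-8β-hydroxy-7αH-germacra-1(10)E,4Z-dien-6α,12-olide (trans-fused lactone)
Conditions: K2CO3 (cat.), MeOH, 0 °C → rt; AcOH; then pyridinium p-toluenesulfonate (cat.), PhMe, 40 °C
Reagents that add atoms: none
Why: Base-mediated transesterification through the hydroxy methyl ester lets the acyl group equilibrate between O8 and O6, and the trans-fused 6α,12-γ-lactone, the arrangement of the 8β-oxygenated germacranolides, is expected to be the preferred isomer; no stereocentre is involved.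

Step 14
Reactants: 20 8β-hydroxy-6α,12-lactone
Product: 23 3β-(tert-butyldimethylsilyloxy)-8β-hydroxy-7αH-germacra-1(10)E,4Z,11(13)-trien-6α,12-olide, via Mannich base 21 (not isolated), via ammonium iodide 22 (not isolated)
Conditions: LiN(i-Pr)2 (2.5 equiv), THF, −78 °C; (Me2N=CH2)I, −78 °C → rt; then MeI, MeOH, rt; aq NaHCO3
Reagents that add atoms: N,N-dimethylmethyleneiminium iodide (Eschenmoser's salt), C=[N+](C)C.[I-]
Why: Lactone-enolate Mannich reaction with Eschenmoser's salt followed by quaternisation and Hofmann-type elimination installs the exocyclic methylene, the extra base holding the free 8β-hydroxyl as its alkoxide, and the transient C11 centre is removed again.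

Step 15
Reactants: 24 tiglic acid
Product: 25 tiglyl alcohol, (E)-2-methylbut-2-en-1-ol
Conditions: LiAlH4, Et2O, 0 °C
Reagents that add atoms: none
Why: Hydride reduction of the carboxylic acid to the allylic alcohol with retention of the E alkene.

Step 16
Reactants: 25 tiglyl alcohol
Product: 26 [(2S,3S)-2,3-dimethyloxiran-2-yl]methanol
Conditions: Ti(OiPr)4 (cat.), L-(+)-diethyl tartrate, t-BuOOH, 4 Å molecular sieves, CH2Cl2, −20 °C
Reagents that add atoms: tert-butyl hydroperoxide, CC(C)(C)OO
Why: Sharpless asymmetric epoxidation, in which the L-(+)-tartrate–titanium complex delivers oxygen to the alkene face that gives the (2S,3S) epoxy alcohol (methyl groups cis).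

Step 17
Reactants: 26 (2S,3S)-epoxy alcohol
Product: 27 (2R,3S)-2,3-dimethyloxirane-2-carboxylic acid
Conditions: RuCl3 (cat.), NaIO4, CCl4–MeCN–H2O, rt
Reagents that add atoms: water, O
Why: Ruthenium-catalysed periodate oxidation takes the primary epoxy alcohol to the glycidic acid without opening the oxirane; the descriptor at C2 changes only through the priority rules.

Step 18
Reactants: 23 α-methylene lactone with free 8β-OH; 27 (2R,3S)-2,3-dimethyloxirane-2-carboxylic acid
Product: 29 3β-(tert-butyldimethylsilyloxy)-8β-[(2R,3S)-2,3-dimethyloxirane-2-carbonyloxy]-7αH-germacra-1(10)E,4Z,11(13)-trien-6α,12-olide, via mixed anhydride 28 (not isolated)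
Conditions: 27, 2,4,6-Cl3C6H2COCl, Et3N, PhMe, rt; then 23, DMAP, rt
Reagents that add atoms: none
Why: Yamaguchi esterification through the mixed anhydride acylates the hindered 8β-hydroxyl with the α-quaternary, non-epimerisable epoxy acid under mild conditions that the α-methylene lactone tolerates.

Step 19
Reactants: 29 C8 epoxy ester C3 silyl ether
Product: 30 3β-hydroxy-8β-[(2R,3S)-2,3-dimethyloxirane-2-carbonyloxy]-7αH-germacra-1(10)E,4Z,11(13)-trien-6α,12-olide
Conditions: HF·pyridine, pyridine, THF, 0 °C → rt
Reagents that add atoms: none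
Why: Fluoride-mediated desilylation with pyridine-buffered HF should free the allylic C3 alcohol without opening the glycidic ester or adding to the methylene lactone.

Step 20
Reactants: 30 C3 alcohol; 31 isovaleryl chloride
Product: 32 3β-isovaleryloxy-8β-[(2R,3S)-2,3-dimethyloxirane-2-carbonyloxy]-7αH-germacra-1(10)E,4Z,11(13)-trien-6α,12-olide
Conditions: pyridine, DMAP (cat.), CH2Cl2, 0 °C → rt
Reagents that add atoms: none
Why: DMAP-catalysed acylation of the secondary allylic alcohol by the acid chloride, with retention at C3.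

Step 21
Reactants: 32 1(10)-ene diester
Product: 33 target CNP0167461.4, 1β,10α-epoxy-3β-isovaleryloxy-8β-[(2R,3S)-2,3-dimethyloxirane-2-carbonyloxy]-7αH-germacra-4Z,11(13)-dien-6α,12-olide (1R,3S,6R,7R,8R,10R)
Conditions: mCPBA (1.1 equiv), NaHCO3, CH2Cl2, 0 °C
Reagents that add atoms: 3-chloroperoxybenzoic acid, OOC(=O)c1cccc(Cl)c1
Why: Prilezhaev epoxidation, in which the strained trisubstituted E C1=C10 alkene is the most nucleophilic alkene (C4=C5 is deactivated by two allylic acyloxy groups, C11=C13 is conjugated) and peripheral attack on the preferred conformer with C14 on the β face should give the 1β,10α oxirane as in related germacranolides.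

Compound list
1 | (R)-(−)-carvone | CC1=CC[C@H](CC1=O)C(C)=C | starting material
2 | (1R,5R)-cis-carveol | C1C=C(C)[C@H](O)C[C@@H]1C(C)=C | intermediate
3 | (1S,5R)-trans-carveyl 4-nitrobenzoate | C1C=C(C)[C@@H](OC(=O)c2ccc(cc2)[N+](=O)[O-])C[C@@H]1C(C)=C | intermediate
4 | (1S,5R)-trans-carveol | C1C=C(C)[C@@H](O)C[C@@H]1C(C)=C | intermediate
5 | (1S,5R)-trans-carveol TBS ether | C1C=C(C)[C@@H](O[Si](C)(C)C(C)(C)C)C[C@@H]1C(C)=C | intermediate
6 | (4S,6R)-4-(TBS-oxy)-3-methyl-6-(prop-1-en-2-yl)cyclohex-2-en-1-one | O=C1C=C(C)[C@@H](O[Si](C)(C)C(C)(C)C)C[C@@H]1C(C)=C | intermediate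
7 | 2,5-dimethoxytetrahydrofuran (isomer mixture) | COC1CCC(OC)O1 | starting material
8 | 2-methoxy-2,3-dihydrofuran (racemic) | COC1CC=CO1 | intermediate
9 | 2,3-dibromo-5-methoxytetrahydrofuran (not isolated) | COC1CC(Br)C(Br)O1 | intermediate
10 | 4-bromo-2-methoxy-2,3-dihydrofuran (racemic) | COC1CC(Br)=CO1 | intermediate
11 | (2-methoxy-2,3-dihydrofuran-4-yl)lithium (not isolated) | COC1CC([Li])=CO1 | intermediate
12 | (2-methoxy-2,3-dihydrofuran-4-yl)cerium dichloride (not isolated) | COC1CC([Ce](Cl)Cl)=CO1 | intermediate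
13 | (1R,4S,6R)-4-(TBS-oxy)-1-(2-methoxy-2,3-dihydrofuran-4-yl)-3-methyl-6-(prop-1-en-2-yl)cyclohex-2-en-1-ol (acetal epimers) | O[C@]1(C2=COC(OC)C2)C=C(C)[C@@H](O[Si](C)(C)C(C)(C)C)C[C@@H]1C(C)=C | intermediate
14 | potassium alkoxide of 13 (not isolated) | [K+].[O-][C@]1(C2=COC(OC)C2)C=C(C)[C@@H](O[Si](C)(C)C(C)(C)C)C[C@@H]1C(C)=C | intermediate
15 | potassium C6-enolate of 16, C5 trans to C8 across C6=C7 (not isolated) | [K+].C1/C(C)=C/C[C@H](O[Si](C)(C)C(C)(C)C)/C(C)=C\C([O-])=C2/CC(OC)O[C@H]12 | intermediate
16 | 3β-(TBS-oxy)-8β,12-epoxy-12-methoxy-7αH-germacra-1(10)E,4Z-dien-6-one (C12 epimers) | O=C1/C=C(/C)[C@@H](O[Si](C)(C)C(C)(C)C)C/C=C(\C)C[C@H]2OC(OC)C[C@@H]12 | intermediate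
17 | 3β-(TBS-oxy)-12-hydroxy-8β,12-epoxy-7αH-germacra-1(10)E,4Z-dien-6-one (lactol) | O=C1/C=C(/C)[C@@H](O[Si](C)(C)C(C)(C)C)C/C=C(\C)C[C@H]2OC(O)C[C@@H]12 | intermediate
18 | 3β-(TBS-oxy)-6-oxo-7αH-germacra-1(10)E,4Z-dien-8β,12-olide | O=C1/C=C(/C)[C@@H](O[Si](C)(C)C(C)(C)C)C/C=C(\C)C[C@H]2OC(=O)C[C@@H]12 | intermediate
19 | 3β-(TBS-oxy)-6α-hydroxy-7αH-germacra-1(10)E,4Z-dien-8β,12-olide | O[C@@H]1/C=C(/C)[C@@H](O[Si](C)(C)C(C)(C)C)C/C=C(\C)C[C@H]2OC(=O)C[C@@H]12 | intermediate
20 | 3β-(TBS-oxy)-8β-hydroxy-7αH-germacra-1(10)E,4Z-dien-6α,12-olide | C1C(=O)O[C@@H]2/C=C(/C)[C@@H](O[Si](C)(C)C(C)(C)C)C/C=C(\C)C[C@@H](O)[C@@H]12 | intermediate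
21 | 13-(dimethylamino) Mannich base of 20, C11 epimers (not isolated) | CN(C)CC1C(=O)O[C@@H]2/C=C(/C)[C@@H](O[Si](C)(C)C(C)(C)C)C/C=C(\C)C[C@@H](O)[C@@H]12 | intermediate
22 | trimethylammonium iodide of 21 (not isolated) | C[N+](C)(C)CC1C(=O)O[C@@H]2/C=C(/C)[C@@H](O[Si](C)(C)C(C)(C)C)C/C=C(\C)C[C@@H](O)[C@@H]12.[I-] | intermediate
23 | 3β-(TBS-oxy)-8β-hydroxy-7αH-germacra-1(10)E,4Z,11(13)-trien-6α,12-olide | C=C1C(=O)O[C@@H]2/C=C(/C)[C@@H](O[Si](C)(C)C(C)(C)C)C/C=C(\C)C[C@@H](O)[C@@H]12 | intermediate
24 | tiglic acid | C/C=C(\C)C(=O)O | starting material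
25 | tiglyl alcohol, (E)-2-methylbut-2-en-1-ol | C/C=C(\C)CO | intermediate
26 | [(2S,3S)-2,3-dimethyloxiran-2-yl]methanol | OC[C@]1(C)O[C@H]1C | intermediate
27 | (2R,3S)-2,3-dimethyloxirane-2-carboxylic acid | OC(=O)[C@]1(C)O[C@H]1C | intermediate
28 | mixed anhydride of 27 with 2,4,6-trichlorobenzoic acid (not isolated) | O=C(OC(=O)c1c(Cl)cc(Cl)cc1Cl)[C@]1(C)O[C@H]1C | intermediate
29 | 3β-(TBS-oxy)-8β-[(2R,3S)-2,3-dimethyloxirane-2-carbonyloxy]-7αH-germacra-1(10)E,4Z,11(13)-trien-6α,12-olide | C=C1C(=O)O[C@@H]2/C=C(/C)[C@@H](O[Si](C)(C)C(C)(C)C)C/C=C(\C)C[C@@H](OC(=O)[C@]3(C)O[C@H]3C)[C@@H]12 | intermediate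
30 | 3β-hydroxy-8β-[(2R,3S)-2,3-dimethyloxirane-2-carbonyloxy]-7αH-germacra-1(10)E,4Z,11(13)-trien-6α,12-olide | C=C1C(=O)O[C@@H]2/C=C(/C)[C@@H](O)C/C=C(\C)C[C@@H](OC(=O)[C@]3(C)O[C@H]3C)[C@@H]12 | intermediate
31 | isovaleryl chloride | CC(C)CC(=O)Cl | starting material
32 | 3β-isovaleryloxy-8β-[(2R,3S)-2,3-dimethyloxirane-2-carbonyloxy]-7αH-germacra-1(10)E,4Z,11(13)-trien-6α,12-olide | C=C1C(=O)O[C@@H]2/C=C(/C)[C@@H](OC(=O)CC(C)C)C/C=C(\C)C[C@@H](OC(=O)[C@]3(C)O[C@H]3C)[C@@H]12 | intermediate
33 | CNP0167461.4 (1R,3S,6R,7R,8R,10R; side-chain oxirane 2R,3S) | C=C1C(=O)O[C@@H]2/C=C(/C)[C@@H](OC(=O)CC(C)C)C[C@H]3O[C@]3(C)C[C@@H](OC(=O)[C@]3(C)O[C@H]3C)[C@@H]12 | target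

Total step count: 21. Longest linear sequence: 16 steps (steps 1–5, 8–14 and 18–21); steps 6–7 and 15–17 make the two side fragments.

Steps most likely to fail

Step 9 (ring expansion). The potassium enolate may expel the C8 oxygen by β-elimination with opening of the acetal ring, it may take its proton on the inner face, or a boat or 1,3-shift pathway may compete with the chair. The fallback sets out from 13 and comes back at 16, and it avoids a free enolate at any temperature above −78 °C. The tertiary alcohol is silylated with Me3Si-imidazole to the trimethylsilyl ether of 13 F1. This is heated in base-washed glassware (PhMe, 150–180 °C), where the neutral siloxy-Cope rearrangement should give the ring-expanded trimethylsilyl enol ether F2. F2 is cleaved at −78 °C with Bu4NF buffered by AcOH, so that the fleeting enolate is protonated at once on its outer face to give 16.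

Step 13 (acyl shift from O8 to O6). The equilibrium between the two γ-lactones may rest on the side of the cis-fused 8,12-isomer, or the hydroxy ester may not reclose cleanly. The fallback sets out from 19 and comes back at 20, and it fixes the direction with protecting groups. O6 is silylated (Et3SiCl, imidazole) to the 6-O-triethylsilyl ether of 19 F3. The lactone is opened with MeNH(OMe)·HCl and AlMe3 to the Weinreb amide with free 8β-hydroxyl F4, which is capped with (ClCH2CO)2O and pyridine as the 8-O-chloroacetate F5. Pyridine-buffered HF·pyridine removes the triethylsilyl group selectively and gives the 6α-hydroxy amide F6, which closes under camphorsulfonic acid to the 8-O-chloroacetyl 6α,12-lactone F7. Thiourea and NaHCO3 in EtOH then remove the chloroacetate to give 20.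

Step 5 (allylic oxidation). Hydrogen abstraction may occur at the silyloxy-bearing carbon or in the isopropenyl group, and over-oxidation may erode the enone. The fallback sets out from 4 and comes back at 6, and it replaces C–H oxidation by an epoxide-to-enone transposition. Hydroxyl-directed epoxidation (VO(acac)2, t-BuOOH) gives the syn 2,3-epoxy-trans-carveol F8, and silylation gives its TBS ether F9. PhSeNa (from PhSeSePh and NaBH4, EtOH) opens the oxirane at the secondary carbon to the trans hydroxy selenide F10. H2O2 gives the selenoxide F11, whose syn elimination yields the tertiary allylic alcohol F12. Oxidative 1,3-transposition with pyridinium chlorochromate (C5H5NH)[CrO3Cl] (Dauben–Babler oxidation) then delivers enone 6.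

Further compounds
F1 | step 9 | trimethylsilyl ether of 13 | C[Si](C)(C)O[C@]1(C2=COC(OC)C2)C=C(C)[C@@H](O[Si](C)(C)C(C)(C)C)C[C@@H]1C(C)=C
F2 | step 9 | ring-expanded C6 trimethylsilyl enol ether | C1/C(C)=C/C[C@H](O[Si](C)(C)C(C)(C)C)/C(C)=C\C(O[Si](C)(C)C)=C2/CC(OC)O[C@H]12
F3 | step 13 | 6-O-triethylsilyl ether of 19 | CC[Si](CC)(CC)O[C@@H]1/C=C(/C)[C@@H](O[Si](C)(C)C(C)(C)C)C/C=C(\C)C[C@H]2OC(=O)C[C@@H]12
F4 | step 13 | Weinreb amide with free 8β-hydroxyl and 6-O-triethylsilyl ether | CON(C)C(=O)C[C@H]1[C@H](O[Si](CC)(CC)CC)/C=C(/C)[C@@H](O[Si](C)(C)C(C)(C)C)C/C=C(\C)C[C@H]1O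
F5 | step 13 | 8-O-chloroacetate of F4 | CON(C)C(=O)C[C@H]1[C@H](O[Si](CC)(CC)CC)/C=C(/C)[C@@H](O[Si](C)(C)C(C)(C)C)C/C=C(\C)C[C@H]1OC(=O)CCl
F6 | step 13 | 6α-hydroxy Weinreb amide 8-O-chloroacetate | CON(C)C(=O)C[C@H]1[C@H](O)/C=C(/C)[C@@H](O[Si](C)(C)C(C)(C)C)C/C=C(\C)C[C@H]1OC(=O)CCl
F7 | step 13 | 8-O-chloroacetyl 6α,12-lactone | C1C(=O)O[C@@H]2/C=C(/C)[C@@H](O[Si](C)(C)C(C)(C)C)C/C=C(\C)C[C@@H](OC(=O)CCl)[C@@H]12
F8 | step 5 | syn 2,3-epoxy-trans-carveol | C1[C@H]2O[C@@]2(C)[C@@H](O)C[C@@H]1C(C)=C
F9 | step 5 | TBS ether of F8 | C1[C@H]2O[C@@]2(C)[C@@H](O[Si](C)(C)C(C)(C)C)C[C@@H]1C(C)=C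
F10 | step 5 | trans hydroxy selenide | C1[C@H]([Se]c2ccccc2)[C@@](C)(O)[C@@H](O[Si](C)(C)C(C)(C)C)C[C@@H]1C(C)=C
F11 | step 5 | selenoxide of F10 | C1[C@H]([Se](=O)c2ccccc2)[C@@](C)(O)[C@@H](O[Si](C)(C)C(C)(C)C)C[C@@H]1C(C)=C
F12 | step 5 | tertiary allylic alcohol | C1=C[C@@](C)(O)[C@@H](O[Si](C)(C)C(C)(C)C)C[C@@H]1C(C)=C
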